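## Retrosynthetic overview

1. Target ⇒ MOM removal and Tsuji–Wilkinson excision of a temporary C3 formyl group ⇒ a (2S)-chromane-3-carbaldehyde.
2. Key disconnection C2–C3 of the dihydropyran ring ⇒ an acyclic (S)-sec-alkyl aryl ether with an ortho (E)-propenal arm. In the forward sense an iminium-triggered [1,5]-hydride shift/ring closure (internal redox) closes the only ring that must be made; the benzene ring is bought.
3. Enabling feature: the tertiary C2–H, α to O1, lies 1,5 to C4 across the C8a–C4a edge of the benzene ring. O1 is flanked by the C8 oxygen and the C4 arm, which the C5 methyl twists, so the planar C2 cation keeps a chiral C8a–O1 axis and C3 enters where the hydride left.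
4. O1–C2 comes from Mitsunobu inversion of an (R)-carbinol with a 2-hydroxybenzaldehyde; C3 and the formyl handle come from Wittig homologation of that aldehyde.
5. Fragment 1 (arene) comes from 2,3,4-trimethoxy-6-methylbenzaldehyde. Fragment 2 (carbinol) comes from (2E,6E)-farnesyl bromide, ethyl acetoacetate and an enzymatic reduction.

Key step: step 7

Remark: from the aryl ether onward, locants are those of the final chromane (O1, C2, C3, C4, C4a, C5 to C8, C8a, side chain C1' onward). The stereocentre of the target is read from the SMILES as S.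

## Route

Step 1
Reactants: 1 2,3,4-trimethoxy-6-methylbenzaldehyde
Product: 2 2,3,4-trihydroxy-6-methylbenzaldehyde
Conditions: BBr3 (4 equiv), CH2Cl2, −78 °C to rt; then H2O
Reagents that add atoms: none
Why: Lewis acid ether cleavage, in which BBr3 complexes each aryl methyl ether and bromide removes the methyl group by SN2, is a standard exhaustive demethylation that an aryl aldehyde survives after aqueous work-up.

Step 2
Reactants: 2 2,3,4-trihydroxy-6-methylbenzaldehyde
Product: 3 2-hydroxy-3,4-bis(methoxymethoxy)-6-methylbenzaldehyde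
Conditions: MOMCl (2.2 equiv), i-Pr2NEt (2.5 equiv), CH2Cl2, 0 °C, argon
Reagents that add atoms: chloromethyl methyl ether COCCl
Why: In this selective O-alkylation (acetal protection) the 2-hydroxyl is tied up in a hydrogen bond to the formyl oxygen and is the least nucleophilic, so two equivalents of MOMCl should cap only the 3- and 4-hydroxyls.

Step 3
Reactants: 4 (2E,6E)-farnesyl bromide; 5 ethyl acetoacetate
Product: 7 (5E,9E)-6,10,14-trimethylpentadeca-5,9,13-trien-2-one (farnesylacetone), via farnesylated keto ester 6 (not isolated)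
Conditions: NaOEt, EtOH, 0 °C to rt; then 2 M NaOH aq., 60 °C; then 1 M HCl to pH 4, 40 °C
Reagents that add atoms: none
Why: In this acetoacetic ester synthesis, SN2 alkylation of the stabilised enolate at the primary allylic carbon keeps both E alkenes, and saponification followed by decarboxylation of the β-keto acid leaves the methyl ketone.

Step 4
Reactants: 7 (5E,9E)-farnesylacetone
Product: 8 (2R,5E,9E)-6,10,14-trimethylpentadeca-5,9,13-trien-2-ol
Conditions: R-selective alcohol dehydrogenase from Lactobacillus brevis, NADP+ (cat.), MgCl2 (1 mM), 2-propanol/potassium phosphate buffer pH 7 (1:4), 30 °C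
Reagents that add atoms: none
Why: In this enzymatic ketone reduction (biocatalytic transfer hydrogenation) the binding pocket tells the methyl group from the long chain and delivers the cofactor hydride to the si face (anti-Prelog), which sets the R carbinol centre while 2-propanol recycles the cofactor.

Step 5
Reactants: 3 2-hydroxy-3,4-bis(methoxymethoxy)-6-methylbenzaldehyde; 8 (2R,5E,9E)-6,10,14-trimethylpentadeca-5,9,13-trien-2-ol
Product: 9 2-{[(2S,5E,9E)-6,10,14-trimethylpentadeca-5,9,13-trien-2-yl]oxy}-3,4-bis(methoxymethoxy)-6-methylbenzaldehyde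
Conditions: PPh3, DIAD, toluene, 0 °C to rt
Reagents that add atoms: none
Why: In this Mitsunobu etherification the acidic, formyl-activated phenol displaces the oxyphosphonium group of the secondary alcohol by SN2 with inversion, turning the R carbinol into the S aryl ether.

Step 6
Reactants: 9 the (S)-aryl ether aldehyde
Product: 10 (2E)-3-(2-{[(2S,5E,9E)-6,10,14-trimethylpentadeca-5,9,13-trien-2-yl]oxy}-3,4-bis(methoxymethoxy)-6-methylphenyl)prop-2-enal
Conditions: Ph3P=CHCHO (1.2 equiv), toluene, 90 °C
Reagents that add atoms: (triphenylphosphoranylidene)acetaldehyde O=CC=P(c1ccccc1)(c1ccccc1)c1ccccc1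
Why: Wittig olefination with a stabilised formyl ylide is E-selective and neutral, so the MOM groups, the ether stereocentre and the triene are left alone.

Step 7
Reactants: 10 the (S)-aryl ether enal
Product: 14 (2S)-7,8-bis(methoxymethoxy)-2,5-dimethyl-2-[(3E,7E)-4,8,12-trimethyltrideca-3,7,11-trien-1-yl]chromane-3-carbaldehyde as a C3 epimer mixture, via iminium ion 11 (not isolated), via oxocarbenium enamine 12 (not isolated), via cyclised iminium ion 13 (not isolated)
Conditions: Bn2NH·CF3CO2H (20 mol %), ClCH2CH2Cl, 70 °C, argon; then aqueous work-up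
Reagents that add atoms: none
Why: Proposed new method: the ammonium salt converts the enal into iminium ion 11, whose C4 takes up the tertiary C2–H as hydride in a through-space suprafacial [1,5]-shift, the aryl oxocarbenium/enamine pair 12 collapses at once by attack of the enamine carbon C3 on C2, and hydrolysis of 13 releases the aldehyde and the amine. The closest known reaction type is the [1,5]-hydride shift/ring closure cascade (internal redox reaction, tert-amino effect), shown under iminium catalysis for ortho-dialkylamino cinnamaldehydes and for ether-tethered enals that give spiroethers, and under Lewis acid catalysis for ortho-benzyloxy benzylidene malonates that give benzopyrans, whereas an enantioenriched sec-alkyl aryl ether as donor toward an enal has not been shown. The dihydropyran ring, the only ring closed, forms in a 6-(enolexo)-endo-trig mode. C2 is set by memory of chirality: C3 hangs on the carbon that received the hydride and so meets the face of the planar cation that the hydride left (net retention, as in the self-reproduction of chirality known in the amine series), and racemisation would need the O1=C2 unit to swing through the arene plane about the C8a–O1 axis, which the C8 OMOM group and the C4 arm block, while C3 forms as an epimer mixture that step 8 erases. Site selectivity rests on geometry, since only C2–H lies 1,5 to C4, and reactivity is helped by the C5 methyl and the two ortho neighbours of O1, which twist the enal arm and the O1–C2 bond out of the arene plane so that the para C7 oxygen deactivates C4 less and the O1 lone pair is free to stabilise the cation. The three trisubstituted alkenes should survive because the medium holds only a buffered ammonium salt and because capture of C2 by the nearest alkene would demand a four-membered ring or a secondary cation.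

Step 8
Reactants: 14 the (2S)-chromane-3-carbaldehyde
Product: 15 (2S)-7,8-bis(methoxymethoxy)-2,5-dimethyl-2-[(3E,7E)-4,8,12-trimethyltrideca-3,7,11-trien-1-yl]chromane
Conditions: RhCl(PPh3)3 (1.1 equiv), xylene, 130 °C, argon
Reagents that add atoms: none
Why: In the Tsuji–Wilkinson decarbonylation, oxidative addition of the formyl C–H bond to monovalent rhodium, CO migration and C–H reductive elimination replace CHO by H in a neutral medium, so no C3 enolate forms that could expel the O1 aryloxide, β-oxygenated aldehydes are known to pass this reaction, and C2 is not touched.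

Step 9
Reactants: 15 the bis-MOM chromane
Product: 16 (2S)-2,5-dimethyl-2-[(3E,7E)-4,8,12-trimethyltrideca-3,7,11-trien-1-yl]chromane-7,8-diol (target)
Conditions: p-TsOH·H2O (20 mol %), degassed MeOH, 40 °C, argon
Reagents that add atoms: none
Why: Acid-catalysed acetal exchange with methanol (MOM cleavage) is mild enough for isolated trisubstituted alkenes and for the tertiary aryl ether at C2, and exclusion of air protects the catechol.

## Compound list

1 | 2,3,4-trimethoxy-6-methylbenzaldehyde | O=Cc1c(C)cc(OC)c(OC)c1OC | starting material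
2 | 2,3,4-trihydroxy-6-methylbenzaldehyde | O=Cc1c(C)cc(O)c(O)c1O | intermediate
3 | 2-hydroxy-3,4-bis(methoxymethoxy)-6-methylbenzaldehyde | O=Cc1c(C)cc(OCOC)c(OCOC)c1O | intermediate
4 | (2E,6E)-farnesyl bromide | CC(C)=CCC/C(C)=C/CC/C(C)=C/CBr | starting material
5 | ethyl acetoacetate | CCOC(=O)CC(C)=O | starting material
6 | ethyl (4E,8E)-2-acetyl-5,9,13-trimethyltetradeca-4,8,12-trienoate (racemic) | CC(C)=CCC/C(C)=C/CC/C(C)=C/CC(C(C)=O)C(=O)OCC | intermediate
7 | (5E,9E)-6,10,14-trimethylpentadeca-5,9,13-trien-2-one | CC(C)=CCC/C(C)=C/CC/C(C)=C/CCC(C)=O | intermediate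
8 | (2R,5E,9E)-6,10,14-trimethylpentadeca-5,9,13-trien-2-ol | CC(C)=CCC/C(C)=C/CC/C(C)=C/CC[C@@H](C)O | intermediate
9 | 2-{[(2S,5E,9E)-6,10,14-trimethylpentadeca-5,9,13-trien-2-yl]oxy}-3,4-bis(methoxymethoxy)-6-methylbenzaldehyde | CC(C)=CCC/C(C)=C/CC/C(C)=C/CC[C@H](C)Oc1c(C=O)c(C)cc(OCOC)c1OCOC | intermediate
10 | (2E)-3-(2-{[(2S,5E,9E)-6,10,14-trimethylpentadeca-5,9,13-trien-2-yl]oxy}-3,4-bis(methoxymethoxy)-6-methylphenyl)prop-2-enal | CC(C)=CCC/C(C)=C/CC/C(C)=C/CC[C@H](C)Oc1c(/C=C/C=O)c(C)cc(OCOC)c1OCOC | intermediate
11 | N,N-dibenzyliminium trifluoroacetate of enal 10 | CC(C)=CCC/C(C)=C/CC/C(C)=C/CC[C@H](C)Oc1c(/C=C/C=[N+](Cc2ccccc2)Cc2ccccc2)c(C)cc(OCOC)c1OCOC.[O-]C(=O)C(F)(F)F | intermediate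
12 | aryl oxocarbenium trifluoroacetate bearing an (E)-3-(dibenzylamino)allyl arm (no stereocentre, chiral only through the C8a–O1 axis) | CC(C)=CCC/C(C)=C/CC/C(C)=C/CCC(C)=[O+]c1c(C/C=C/N(Cc2ccccc2)Cc2ccccc2)c(C)cc(OCOC)c1OCOC.[O-]C(=O)C(F)(F)F | intermediate
13 | N,N-dibenzyliminium trifluoroacetate of aldehyde 14 | CC(C)=CCC/C(C)=C/CC/C(C)=C/CC[C@@]1(C)C(C=[N+](Cc3ccccc3)Cc3ccccc3)Cc2c(C)cc(OCOC)c(OCOC)c2O1.[O-]C(=O)C(F)(F)F | intermediate
14 | (2S)-7,8-bis(methoxymethoxy)-2,5-dimethyl-2-[(3E,7E)-4,8,12-trimethyltrideca-3,7,11-trien-1-yl]chromane-3-carbaldehyde (both C3 epimers) | CC(C)=CCC/C(C)=C/CC/C(C)=C/CC[C@@]1(C)C(C=O)Cc2c(C)cc(OCOC)c(OCOC)c2O1 | intermediate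
15 | (2S)-7,8-bis(methoxymethoxy)-2,5-dimethyl-2-[(3E,7E)-4,8,12-trimethyltrideca-3,7,11-trien-1-yl]chromane | CC(C)=CCC/C(C)=C/CC/C(C)=C/CC[C@@]1(C)CCc2c(C)cc(OCOC)c(OCOC)c2O1 | intermediate
16 | (2S)-2,5-dimethyl-2-[(3E,7E)-4,8,12-trimethyltrideca-3,7,11-trien-1-yl]chromane-7,8-diol | CC(C)=CCC/C(C)=C/CC/C(C)=C/CC[C@@]1(C)CCc2c(C)cc(O)c(O)c2O1 | target

## Step count and risks

Total step count: 9.
Longest linear sequence: 7 steps (steps 1, 2, 5, 6, 7, 8, 9, or equally steps 3, 4, 5, 6, 7, 8, 9).

**Step 7 (Proposed new method).**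
- Hydride transfer may be too slow, because an aryl ether is a weaker donor than an amine.
- Proton transfer inside the ion pair may dealkylate O1.
- Stereochemical memory may erode, either through rotation about the C8a–O1 axis or through reversible amine-mediated β-elimination of O1 from the product.
- The fallback sets out from 9 and comes back at 15.
  - Pinnick oxidation of 9 (NaClO2, NaH2PO4, 2-methyl-2-butene, t-BuOH/H2O) would give the benzoic acid F1.
  - 1-Chloro-N,N,2-trimethylpropenylamine in CH2Cl2 would convert it under neutral conditions into the acid chloride F2, and CH2N2/Et3N in Et2O would give the α-diazoketone F3.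
  - Slow addition of F3 to Rh2(OAc)4 (1 mol %) in CH2Cl2 would use the known carbenoid insertion into a C–H bond next to an ether oxygen. This is concerted and proceeds with retention, and it would give the (2S)-chroman-4-one F4.
  - Condensation with TsNHNH2 (EtOH, 50 °C) would give the tosylhydrazone F5. Catecholborane (CHCl3, 0 °C) followed by NaOAc·3H2O (reflux) would reduce it to the methylene compound 15.

**Step 8.**
- Oxidative addition may be slow at a formyl group next to the quaternary C2.
- β-Hydride elimination toward C4 or thermal β-elimination of the aryloxide may compete.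
- The fallback sets out from 14 and comes back at 15.
  - Pinnick oxidation would give the chromane-3-carboxylic acid F6.
  - DCC and N-hydroxypyridine-2-thione (CH2Cl2, dark) would give the thiohydroxamate ester F7.
  - Visible-light irradiation with a large excess of t-BuSH (toluene, 0 °C) would deliver 15 by Barton reductive decarboxylation. The high thiol concentration serves to outrun 5-exo cyclisation of the C3 radical onto the nearest alkene.

**Step 5.**
- The phenol is flanked on both sides, so activation of the alcohol may end in elimination, or substitution may proceed with incomplete inversion.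
- The fallback sets out from 8 (with 3) and comes back at 9.
  - MsCl/Et3N (CH2Cl2, 0 °C) would give the (R)-mesylate F8.
  - The cesium phenoxide of 3 (Cs2CO3, DMF, 50 °C) would displace it by SN2 with inversion.

## Further compounds

F1 | step 7 | 2-{[(2S,5E,9E)-6,10,14-trimethylpentadeca-5,9,13-trien-2-yl]oxy}-3,4-bis(methoxymethoxy)-6-methylbenzoic acid | CC(C)=CCC/C(C)=C/CC/C(C)=C/CC[C@H](C)Oc1c(C(=O)O)c(C)cc(OCOC)c1OCOC
F2 | step 7 | acid chloride of F1 | CC(C)=CCC/C(C)=C/CC/C(C)=C/CC[C@H](C)Oc1c(C(=O)Cl)c(C)cc(OCOC)c1OCOC
F3 | step 7 | 2-diazo-1-aryl ethanone derived from F2 | CC(C)=CCC/C(C)=C/CC/C(C)=C/CC[C@H](C)Oc1c(C(=O)C=[N+]=[N-])c(C)cc(OCOC)c1OCOC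
F4 | step 7 | (2S)-7,8-bis(methoxymethoxy)-2,5-dimethyl-2-[(3E,7E)-4,8,12-trimethyltrideca-3,7,11-trien-1-yl]chroman-4-one | CC(C)=CCC/C(C)=C/CC/C(C)=C/CC[C@@]1(C)CC(=O)c2c(C)cc(OCOC)c(OCOC)c2O1
F5 | step 7 | tosylhydrazone of F4 | CC(C)=CCC/C(C)=C/CC/C(C)=C/CC[C@@]1(C)CC(=NNS(=O)(=O)c3ccc(C)cc3)c2c(C)cc(OCOC)c(OCOC)c2O1
F6 | step 8 | (2S)-7,8-bis(methoxymethoxy)-2,5-dimethyl-2-[(3E,7E)-4,8,12-trimethyltrideca-3,7,11-trien-1-yl]chromane-3-carboxylic acid (both C3 epimers) | CC(C)=CCC/C(C)=C/CC/C(C)=C/CC[C@@]1(C)C(C(=O)O)Cc2c(C)cc(OCOC)c(OCOC)c2O1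
F7 | step 8 | 2-thioxopyridin-1(2H)-yl ester of F6 | CC(C)=CCC/C(C)=C/CC/C(C)=C/CC[C@@]1(C)C(C(=O)ON3C=CC=CC3=S)Cc2c(C)cc(OCOC)c(OCOC)c2O1
F8 | step 5 | (2R,5E,9E)-6,10,14-trimethylpentadeca-5,9,13-trien-2-yl methanesulfonate | CC(C)=CCC/C(C)=C/CC/C(C)=C/CC[C@@H](C)OS(C)(=O)=O
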